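Labdane numbering is used. The key step exploits the oxygenated two-carbon edge C6–C7 of ring B, which lies between ring-fusion carbon C5 and carbinol carbon C8: ring B is cut at C5–C6 and C7–C8 and C6–C7 becomes an acetyl unit. The precursor is an enantioenriched ring A 1,3-diketone, (S)-2,2,6-trimethyl-6-propanoylcyclohexanone, in which C8 is the only enolizable carbon and C5 the only carbonyl able to condense. In one flask, C-acylation at C8 and aldol condensation of the diketone dianion (C6) onto C5 close ring B as an enedione. Its C5=C6 bond and C7 and C9 carbonyls then let the axial C10 methyl direct C5, C6, C7, C8 and C9.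

Key step: step 6

Remark on numbering: C1–C5 and C10 form ring A, C5–C10 ring B, C11–C16 the side chain; C17 is the methyl on C8, C18/C19 the methyls on C4, C20 the methyl on C10.
Assumption: (S)-t-Bu-PHOX is taken to give the (S)-ketone 4 in step 2, as in the parent 2-methylcyclohexanone case; if the sense is opposite, the (R)-ligand is used.

Step 1
Reactants: 1 2,2,6-trimethylcyclohexan-1-one (racemic); 2 allyl chloroformate
Product: 3 prop-2-en-1-yl 2,6,6-trimethylcyclohex-1-en-1-yl carbonate
Conditions: LiHMDS, THF, 0 °C; then 2, −78 → 23 °C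
Reagents that add atoms: allyl chloroformate (C=CCOC(Cl)=O)
Why: The only α-hydrogen of 1 sits on the future C10, so a single lithium enolate forms and is O-acylated by the hard chloroformate (enolate O-acylation), which also erases the stereocentre of the racemic ketone.

Step 2
Reactants: 3 prop-2-en-1-yl 2,6,6-trimethylcyclohex-1-en-1-yl carbonate
Product: 4 (2S)-2,6,6-trimethyl-2-(prop-2-en-1-yl)cyclohexan-1-one
Conditions: Pd2(dba)3 (cat.), (S)-t-Bu-PHOX (cat.), THF, 25 °C
Reagents that add atoms: none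
Why: Tsuji-type decarboxylative asymmetric allylic alkylation: zerovalent palladium ionizes the allyl carbonate, CO2 is lost, and the enolate recombines with the π-allyl unit inside the chiral P,N-ligand sphere, which sets the quaternary C10 centre by ligand control.

Step 3
Reactants: 4 (2S)-2,6,6-trimethyl-2-(prop-2-en-1-yl)cyclohexan-1-one
Product: 5 (6S)-2,2,6-trimethyl-6-[(1E)-prop-1-en-1-yl]cyclohexan-1-one
Conditions: RuHCl(CO)(PPh3)3 (cat.), toluene, 80 °C
Reagents that add atoms: none
Why: Ruthenium hydride alkene isomerization (hydrometalation/β-hydride elimination) should move the terminal double bond one position to the more stable E-propenyl group and then stop at the quaternary C10, which is not touched.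

Step 4
Reactants: 5 (6S)-2,2,6-trimethyl-6-[(1E)-prop-1-en-1-yl]cyclohexan-1-one; 6 ozone
Product: 7 (1S)-1,3,3-trimethyl-2-oxocyclohexane-1-carbaldehyde
Conditions: O3, CH2Cl2, −78 °C; then Me2S, −78 → 23 °C
Reagents that add atoms: ozone ([O-][O+]=O)
Why: Ozonolysis with reductive work-up cleaves the propenyl C=C to give C9 as an aldehyde on the quaternary carbon, a β-keto aldehyde that cannot enolize and therefore keeps C10 intact.

Step 5
Reactants: 7 (1S)-1,3,3-trimethyl-2-oxocyclohexane-1-carbaldehyde; 8 ethylmagnesium bromide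
Product: 10 (6S)-2,2,6-trimethyl-6-propanoylcyclohexan-1-one, via bromomagnesium alkoxide 9 (not isolated)
Conditions: EtMgBr, THF, −78 °C; then 1,1'-(azodicarbonyl)dipiperidine, 0 → 23 °C
Reagents that add atoms: ethylmagnesium bromide (CC[Mg]Br)
Why: Grignard addition should occur only at the aldehyde because the ring ketone is flanked by two quaternary carbons, and the magnesium alkoxide is then oxidized in the same flask by hydride transfer to the azodicarboxamide (Mukaiyama-type oxidation of magnesium alkoxides), which erases the transient carbinol centre.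

Step 6
Reactants: 10 (6S)-2,2,6-trimethyl-6-propanoylcyclohexan-1-one; 11 1-acetyl-1H-benzotriazole
Product: 14 (8aR)-2,5,5,8a-tetramethyl-6,7,8,8a-tetrahydronaphthalene-1,3(2H,5H)-dione, via triketone 12 (not isolated), via ketol 13 (not isolated)
Conditions: LiHMDS (2.1 equiv), THF, −78 °C; 11, −78 → −20 °C; LDA (1.5 equiv), −78 → 0 °C; then 2 M HCl, 23 °C
Reagents that add atoms: 1-acetyl-1H-benzotriazole (CC(=O)n1nnc2ccccc21)
Why: C8 is the only enolizable carbon of 10, so LiHMDS gives one enolate, which is C-acylated by the N-acylbenzotriazole (Claisen-type acylation, C7–C8) to the 2-methyl-1,3-diketone 12, held as its lithium enolate by the second equivalent of base. LDA then removes a proton from the acetyl methyl C6, and the terminal carbon of this 1,3-diketone dianion adds to the C5 ring ketone (intramolecular aldol, C5–C6) in a 6-(enolendo)-exo-trig closure of ring B; the acidic work-up dehydrates the strained tertiary ketol 13, and this elimination can only run towards C6 because C4 and C10 are quaternary. The closest known reaction types are the C-acylation of ketone enolates with N-acylbenzotriazoles and the γ-aldol cyclodehydration of 1,3-diketone dianions (the ring-closing half of a Robinson annulation). No new stereocentre has to be controlled: C10 is carried through, C5 and C6 become sp2, and C8 stays an enolized or epimerizable centre that is set in step 8. The selectivity needed is site selectivity (C-acylation at C8, deprotonation at C6, attack on C5 and not on C9), and the substrate secures it, since C5 and C10 bear no α-hydrogens, C9 is masked as the enolate and only closure onto C5 gives a six-membered ring.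

Step 7
Reactants: 14 (8aR)-2,5,5,8a-tetramethyl-6,7,8,8a-tetrahydronaphthalene-1,3(2H,5H)-dione
Product: 15 (4aR,8aR)-2,5,5,8a-tetramethyl-4a,5,6,7,8,8a-hexahydronaphthalene-1,3(2H,4H)-dione
Conditions: H2 (1 atm), 10% Pd/C, EtOAc, 23 °C
Reagents that add atoms: none
Why: Heterogeneous hydrogenation of the trisubstituted C5=C6 bond should deliver hydrogen to the face opposite the C10 methyl and the axial C4 methyl, which sets C5 with the trans ring fusion.

Step 8
Reactants: 15 (4aR,8aR)-2,5,5,8a-tetramethyl-4a,5,6,7,8,8a-hexahydronaphthalene-1,3(2H,4H)-dione; 16 dimethyldioxirane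
Product: 17 (2S,4aR,8aR)-2-hydroxy-2,5,5,8a-tetramethyl-4a,5,6,7,8,8a-hexahydronaphthalene-1,3(2H,4H)-dione
Conditions: dimethyldioxirane (acetone solution), acetone, 0 °C
Reagents that add atoms: dimethyldioxirane (CC1(C)OO1)
Why: α-Hydroxylation of a 1,3-diketone through epoxidation of its enol: in the trans-fused system the C10 methyl is axial and 1,3-related to C8, so the oxidant should attack C8 from the opposite face and leave the hydroxyl equatorial and the C8 methyl axial.

Step 9
Reactants: 17 (2S,4aR,8aR)-2-hydroxy-2,5,5,8a-tetramethyl-4a,5,6,7,8,8a-hexahydronaphthalene-1,3(2H,4H)-dione; 16 dimethyldioxirane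
Product: 20 (2R,4S,4aR,8aR)-2,4-dihydroxy-2,5,5,8a-tetramethyl-4a,5,6,7,8,8a-hexahydronaphthalene-1,3(2H,4H)-dione, via bis(trimethylsilyl) enol ether 18 (not isolated), via bis(trimethylsilyl) ketol 19 (not isolated)
Conditions: TMSOTf, Et3N, CH2Cl2, 0 °C; then dimethyldioxirane, acetone, −40 °C; then citric acid, MeOH, 23 °C
Reagents that add atoms: dimethyldioxirane (CC1(C)OO1)
Why: Rubottom oxidation: C6 is the only enolizable position left, silylation also caps the tertiary hydroxyl against base-induced α-ketol rearrangement, and the oxidant should reach C6 only from the face opposite the axial methyls on C4 and C10, giving the equatorial hydroxyl, which is also the thermodynamically preferred epimer at this epimerizable centre.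

Step 10
Reactants: 20 (2R,4S,4aR,8aR)-2,4-dihydroxy-2,5,5,8a-tetramethyl-4a,5,6,7,8,8a-hexahydronaphthalene-1,3(2H,4H)-dione
Product: 21 (2S,3R,4S,4aR,8aR)-2,3,4-trihydroxy-2,5,5,8a-tetramethyl-3,4,4a,5,6,7,8,8a-octahydronaphthalen-1(2H)-one
Conditions: NaBH4, CeCl3·7H2O, MeOH, −78 °C
Reagents that add atoms: none
Why: Luche reduction: hydride should add to the C7 carbonyl, which is less hindered and more activated than C9 (C9 lies between two fully substituted carbons), along the axial trajectory opposite the axial C8 methyl, giving the equatorial C7 hydroxyl trans to both neighbouring hydroxyls.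

Step 11
Reactants: 21 (2S,3R,4S,4aR,8aR)-2,3,4-trihydroxy-2,5,5,8a-tetramethyl-3,4,4a,5,6,7,8,8a-octahydronaphthalen-1(2H)-one; 22 (trimethylsilyl)methyllithium
Product: 24 (1S,2R,3R,4aR,8aR)-3,4a,8,8-tetramethyl-4-methylidenedecahydronaphthalene-1,2,3-triol, via β-hydroxysilane 23 (not isolated)
Conditions: CeCl3, TMSCH2Li (6 equiv), THF, −78 → 0 °C; aq. NH4Cl; then KH, THF, 0 → 23 °C
Reagents that add atoms: (trimethylsilyl)methyllithium ([Li]C[Si](C)(C)C)
Why: Peterson olefination: both axial methyls (on C8 and C10) lie on one face, so the small organocerium reagent can add to the C9 carbonyl along the open axial trajectory at low temperature (where retro-aldol of the β-alkoxy ketone is slow), and potassium alkoxide-induced syn elimination of silanolate then gives the exocyclic C9=C11 methylene.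

Step 12
Reactants: 25 prop-2-yn-1-ol; 26 methylmagnesium bromide; 27 iodine
Product: 29 (2Z)-3-iodo-2-methylprop-2-en-1-ol, via vinylmagnesium alkoxide 28 (not isolated)
Conditions: MeMgBr (3 equiv), CuI (cat.), Et2O, −10 → 23 °C; then I2, −40 → 0 °C
Reagents that add atoms: methylmagnesium bromide (C[Mg]Br); iodine (II)
Why: Copper-catalysed carbomagnesiation of the propargylic magnesium alkoxide: chelation to the alkoxide enforces anti addition with methyl on C2 and magnesium on C3, and iodinolysis with retention gives the Z-iodoalkene that later becomes the C12=C13 bond.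

Step 13
Reactants: 29 (2Z)-3-iodo-2-methylprop-2-en-1-ol
Product: 30 (2Z)-3-iodo-2-methylprop-2-enal
Conditions: MnO2 (excess), CH2Cl2, 23 °C, dark
Reagents that add atoms: none
Why: Activated MnO2 oxidizes the allylic alcohol to the enal under neutral conditions that should leave the vinyl iodide and its Z geometry untouched.

Step 14
Reactants: 30 (2Z)-3-iodo-2-methylprop-2-enal; 31 methyltriphenylphosphonium bromide
Product: 32 (1Z)-1-iodo-2-methylbuta-1,3-diene
Conditions: Ph3PCH3Br, NaHMDS, THF, 0 °C; then 30, −78 → 0 °C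
Reagents that add atoms: methyltriphenylphosphonium bromide (C[P+](c1ccccc1)(c1ccccc1)c1ccccc1.[Br-])
Why: Wittig methylenation with the non-stabilized ylide at low temperature converts the aldehyde into the terminal vinyl group (C14=C15) without touching the trisubstituted iodoalkene.

Step 15
Reactants: 24 (1S,2R,3R,4aR,8aR)-3,4a,8,8-tetramethyl-4-methylidenedecahydronaphthalene-1,2,3-triol; 33 9-borabicyclo[3.3.1]nonane; 32 (1Z)-1-iodo-2-methylbuta-1,3-diene
Product: 35 (1S,2R,3R,4S,4aR,8aR)-3,4a,8,8-tetramethyl-4-[(2Z)-3-methylpenta-2,4-dien-1-yl]decahydronaphthalene-1,2,3-triol, via B-alkyl-9-BBN 34 (not isolated)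
Conditions: 9-BBN (excess), THF, 60 °C; then H2O; Pd(dppf)Cl2 (cat.), AsPh3, Cs2CO3, 32, DMF/THF/H2O, 23 °C
Reagents that add atoms: none
Why: Anti-Markovnikov hydroboration of the 1,1-disubstituted alkene from the face opposite the axial C8 and C10 methyls sets C9 (hydrogen axial, side chain equatorial), and B-alkyl Suzuki–Miyaura coupling joins C11 to C12 with retention of the Z geometry of the iodide.

Step 16
Reactants: 35 (1S,2R,3R,4S,4aR,8aR)-3,4a,8,8-tetramethyl-4-[(2Z)-3-methylpenta-2,4-dien-1-yl]decahydronaphthalene-1,2,3-triol; 36 acetic anhydride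
Product: 37 (1S,2R,3R,4S,4aR,8aR)-3-hydroxy-3,4a,8,8-tetramethyl-4-[(2Z)-3-methylpenta-2,4-dien-1-yl]decahydronaphthalene-1,2-diyl diacetate
Conditions: Ac2O, pyridine, DMAP (cat.), CH2Cl2, 23 °C
Reagents that add atoms: acetic anhydride (CC(=O)OC(C)=O)
Why: Nucleophile-catalysed acetylation should esterify the two secondary equatorial hydroxyls on C6 and C7, while the hindered tertiary C8 hydroxyl is not acylated under these mild conditions and the diene is inert.

Compound list
1 | 2,2,6-trimethylcyclohexan-1-one (racemic) | CC1CCCC(C)(C)C1=O | starting material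
2 | allyl chloroformate | C=CCOC(Cl)=O | starting material
3 | prop-2-en-1-yl 2,6,6-trimethylcyclohex-1-en-1-yl carbonate | C=CCOC(=O)OC1=C(C)CCCC1(C)C | intermediate
4 | (2S)-2,6,6-trimethyl-2-(prop-2-en-1-yl)cyclohexan-1-one | O=C1C(C)(C)CCC[C@]1(CC=C)C | intermediate
5 | (6S)-2,2,6-trimethyl-6-[(1E)-prop-1-en-1-yl]cyclohexan-1-one | O=C1C(C)(C)CCC[C@]1(/C=C/C)C | intermediate
6 | ozone | [O-][O+]=O | starting material
7 | (1S)-1,3,3-trimethyl-2-oxocyclohexane-1-carbaldehyde | O=C1C(C)(C)CCC[C@]1(C=O)C | intermediate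
8 | ethylmagnesium bromide | CC[Mg]Br | starting material
9 | bromomagnesium alkoxide of (6S)-6-(1-hydroxypropyl)-2,2,6-trimethylcyclohexan-1-one (carbinol epimers) | O=C1C(C)(C)CCC[C@]1(C(CC)O[Mg]Br)C | intermediate
10 | (6S)-2,2,6-trimethyl-6-propanoylcyclohexan-1-one | O=C1C(C)(C)CCC[C@]1(C(=O)CC)C | intermediate
11 | 1-acetyl-1H-benzotriazole | CC(=O)n1nnc2ccccc21 | starting material
12 | 2-methyl-1-[(1S)-1,3,3-trimethyl-2-oxocyclohexyl]butane-1,3-dione (present as its lithium enolate) | O=C1C(C)(C)CCC[C@]1(C(=O)C(C)C(C)=O)C | intermediate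
13 | (8aR)-4a-hydroxy-2,5,5,8a-tetramethyl-4a,5,6,7,8,8a-hexahydronaphthalene-1,3(2H,4H)-dione (present as its lithium salt; C2 and C4a not assigned) | CC1C(=O)CC2(O)C(C)(C)CCC[C@@]2(C)C1=O | intermediate
14 | (8aR)-2,5,5,8a-tetramethyl-6,7,8,8a-tetrahydronaphthalene-1,3(2H,5H)-dione (C2 epimers and enol) | CC1C(=O)C=C2C(C)(C)CCC[C@@]2(C)C1=O | intermediate
15 | (4aR,8aR)-2,5,5,8a-tetramethyl-4a,5,6,7,8,8a-hexahydronaphthalene-1,3(2H,4H)-dione (C2 epimers and enol) | CC1C(=O)C[C@@H]2C(C)(C)CCC[C@@]2(C)C1=O | intermediate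
16 | dimethyldioxirane | CC1(C)OO1 | starting material
17 | (2S,4aR,8aR)-2-hydroxy-2,5,5,8a-tetramethyl-4a,5,6,7,8,8a-hexahydronaphthalene-1,3(2H,4H)-dione | C[C@]1(O)C(=O)C[C@@H]2C(C)(C)CCC[C@@]2(C)C1=O | intermediate
18 | (2S,4aR,8aR)-2,5,5,8a-tetramethyl-2,3-bis[(trimethylsilyl)oxy]-4a,5,6,7,8,8a-hexahydronaphthalen-1(2H)-one | C[C@]1(O[Si](C)(C)C)C(O[Si](C)(C)C)=C[C@@H]2C(C)(C)CCC[C@@]2(C)C1=O | intermediate
19 | (2R,4S,4aR,8aR)-2,5,5,8a-tetramethyl-2,4-bis[(trimethylsilyl)oxy]-4a,5,6,7,8,8a-hexahydronaphthalene-1,3(2H,4H)-dione | C[C@]1(O[Si](C)(C)C)C(=O)[C@@H](O[Si](C)(C)C)[C@@H]2C(C)(C)CCC[C@@]2(C)C1=O | intermediate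
20 | (2R,4S,4aR,8aR)-2,4-dihydroxy-2,5,5,8a-tetramethyl-4a,5,6,7,8,8a-hexahydronaphthalene-1,3(2H,4H)-dione | C[C@]1(O)C(=O)[C@@H](O)[C@@H]2C(C)(C)CCC[C@@]2(C)C1=O | intermediate
21 | (2S,3R,4S,4aR,8aR)-2,3,4-trihydroxy-2,5,5,8a-tetramethyl-3,4,4a,5,6,7,8,8a-octahydronaphthalen-1(2H)-one | C[C@]1(O)[C@H](O)[C@@H](O)[C@@H]2C(C)(C)CCC[C@@]2(C)C1=O | intermediate
22 | (trimethylsilyl)methyllithium | [Li]C[Si](C)(C)C | starting material
23 | (1S,2R,3S,4aR,8aR)-3,4a,8,8-tetramethyl-4-[(trimethylsilyl)methyl]decahydronaphthalene-1,2,3,4-tetrol (C4 not assigned) | C[C@]1(O)[C@H](O)[C@@H](O)[C@@H]2C(C)(C)CCC[C@@]2(C)C1(O)C[Si](C)(C)C | intermediate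
24 | (1S,2R,3R,4aR,8aR)-3,4a,8,8-tetramethyl-4-methylidenedecahydronaphthalene-1,2,3-triol | C[C@]1(O)[C@H](O)[C@@H](O)[C@@H]2C(C)(C)CCC[C@@]2(C)C1=C | intermediate
25 | prop-2-yn-1-ol | C#CCO | starting material
26 | methylmagnesium bromide | C[Mg]Br | starting material
27 | iodine | II | starting material
28 | (Z)-3-(bromomagnesio)-2-methylprop-2-en-1-yloxymagnesium bromide | Br[Mg]/C=C(C)\CO[Mg]Br | intermediate
29 | (2Z)-3-iodo-2-methylprop-2-en-1-ol | I/C=C(C)\CO | intermediate
30 | (2Z)-3-iodo-2-methylprop-2-enal | I/C=C(C)\C=O | intermediate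
31 | methyltriphenylphosphonium bromide | C[P+](c1ccccc1)(c1ccccc1)c1ccccc1.[Br-] | starting material
32 | (1Z)-1-iodo-2-methylbuta-1,3-diene | I/C=C(C)\C=C | intermediate
33 | 9-borabicyclo[3.3.1]nonane (9-BBN) | C1CC2CCCC(C1)B2 | starting material
34 | 9-{[(1S,2R,3R,4S,4aR,8aR)-2,3,4-trihydroxy-2,5,5,8a-tetramethyldecahydronaphthalen-1-yl]methyl}-9-borabicyclo[3.3.1]nonane | C[C@]1(O)[C@H](O)[C@@H](O)[C@@H]2C(C)(C)CCC[C@@]2(C)[C@@H]1CB1C2CCCC1CCC2 | intermediate
35 | (1S,2R,3R,4S,4aR,8aR)-3,4a,8,8-tetramethyl-4-[(2Z)-3-methylpenta-2,4-dien-1-yl]decahydronaphthalene-1,2,3-triol | C=C/C(C)=C\C[C@@H]1[C@@](C)(O)[C@H](O)[C@@H](O)[C@@H]2C(C)(C)CCC[C@]21C | intermediate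
36 | acetic anhydride | CC(=O)OC(C)=O | starting material
37 | (1S,2R,3R,4S,4aR,8aR)-3-hydroxy-3,4a,8,8-tetramethyl-4-[(2Z)-3-methylpenta-2,4-dien-1-yl]decahydronaphthalene-1,2-diyl diacetate | C=C/C(C)=C\C[C@@H]1[C@@](C)(O)[C@H](OC(C)=O)[C@@H](OC(C)=O)[C@@H]2C(C)(C)CCC[C@]21C | target

Total step count: 16. Longest linear sequence: 13 steps (steps 1–11, 15 and 16); steps 12–14 make the side-chain iodide 32.

The three steps most likely to fail are steps 6, 11 and 15.

Step 6 may fail through retro-Claisen cleavage of the triketone enolate, O- instead of C-acylation, reversal of the aldol addition at the congested C5 carbonyl before water is lost, or acid-induced skeletal rearrangement of the cross-conjugated product during dehydration. The fallback sets out from 10 and swaps the acylation/aldol pair for a conjugate addition/olefination pair. The sodium enolate of 10 (NaH, THF/DMF) is treated with vinyltriphenylphosphonium bromide, so that Michael addition of C8 is followed in the same flask by intramolecular Wittig closure onto the C5 ketone. This should give (8aR)-2,5,5,8a-tetramethyl-3,5,6,7,8,8a-hexahydronaphthalen-1(2H)-one F1. Allylic oxidation of its only allylic methylene, C7 (CrO3·3,5-dimethylpyrazole, CH2Cl2, −20 °C), then comes back to the route at 14.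

Step 11 may fail through lack of addition at the C9 carbonyl between two fully substituted carbons, retro-aldol fragmentation of the β-alkoxy ketone, or α-ketol rearrangement under the basic conditions. The fallback sets out from 15 and brings C11 in before C8 is oxidized.
- Acid-catalysed enol ether formation (MeOH, trimethyl orthoformate, TsOH) should occur at the less hindered C7 oxygen and give (4aR,8aR)-3-methoxy-2,5,5,8a-tetramethyl-4a,5,6,7,8,8a-hexahydronaphthalen-1(4H)-one F2.
- Addition of MeLi/CeCl3 to the C9 carbonyl gives (4aR,8aR)-3-methoxy-1,2,5,5,8a-pentamethyl-1,4,4a,5,6,7,8,8a-octahydronaphthalen-1-ol F3.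
- Aqueous HCl hydrolyses and dehydrates F3 (Stork–Danheiser transposition) to (4aR,8aR)-3,4,4a,8,8-pentamethyl-4a,5,6,7,8,8a-hexahydronaphthalen-2(1H)-one F4.
- Kinetic deprotonation at C6 (LDA, −78 °C) and oxidation with 2-(phenylsulfonyl)-3-phenyloxaziridine gives (1S,4aR,8aR)-1-hydroxy-3,4,4a,8,8-pentamethyl-4a,5,6,7,8,8a-hexahydronaphthalen-2(1H)-one F5.
- KHMDS (2.2 equiv) then forms the extended dienolate by deprotonation at C11, and the same oxaziridine hydroxylates its α-carbon C8 opposite the axial C10 methyl with deconjugation, giving (1S,3R,4aR,8aR)-1,3-dihydroxy-3,4a,8,8-tetramethyl-4-methylidene-3,4,4a,5,6,7,8,8a-octahydronaphthalen-2(1H)-one F6.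
- Luche reduction of the single remaining ketone returns to the route at 24.

Step 15 may fail through sluggish hydroboration of the hindered exocyclic alkene, consumption of the borane by the free hydroxyls, or slow transmetalation of the β-branched alkylborane followed by protodeboronation. The fallback sets out from 24 and replaces the boron coupling by an oxidation/zinc sequence.
- BH3·SMe2 then NaOH/H2O2 gives (1S,2R,3R,4R,4aR,8aR)-4-(hydroxymethyl)-3,4a,8,8-tetramethyldecahydronaphthalene-1,2,3-triol F7.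
- Selective iodination of the primary hydroxyl (I2, PPh3, imidazole) gives (1S,2R,3R,4S,4aR,8aR)-4-(iodomethyl)-3,4a,8,8-tetramethyldecahydronaphthalene-1,2,3-triol F8.
- Acetylation (Ac2O, pyridine, DMAP) gives (1S,2R,3R,4S,4aR,8aR)-3-hydroxy-4-(iodomethyl)-3,4a,8,8-tetramethyldecahydronaphthalene-1,2-diyl diacetate F9.
- Zinc insertion (Zn, LiCl, THF) gives {[(1S,2R,3R,4S,4aR,8aR)-3,4-diacetoxy-2-hydroxy-2,5,5,8a-tetramethyldecahydronaphthalen-1-yl]methyl}zinc iodide F10.
- Negishi coupling of F10 with 32 (Pd(PPh3)4, THF) comes back to the route at the target 37.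

Further compounds
F1 | step 6 | (8aR)-2,5,5,8a-tetramethyl-3,5,6,7,8,8a-hexahydronaphthalen-1(2H)-one | CC1CC=C2C(C)(C)CCC[C@@]2(C)C1=O
F2 | step 11 | (4aR,8aR)-3-methoxy-2,5,5,8a-tetramethyl-4a,5,6,7,8,8a-hexahydronaphthalen-1(4H)-one | CC1=C(OC)C[C@@H]2C(C)(C)CCC[C@@]2(C)C1=O
F3 | step 11 | (4aR,8aR)-3-methoxy-1,2,5,5,8a-pentamethyl-1,4,4a,5,6,7,8,8a-octahydronaphthalen-1-ol | CC1=C(OC)C[C@@H]2C(C)(C)CCC[C@@]2(C)C1(C)O
F4 | step 11 | (4aR,8aR)-3,4,4a,8,8-pentamethyl-4a,5,6,7,8,8a-hexahydronaphthalen-2(1H)-one | CC=1C(=O)C[C@@H]2C(C)(C)CCC[C@@]2(C)C=1C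
F5 | step 11 | (1S,4aR,8aR)-1-hydroxy-3,4,4a,8,8-pentamethyl-4a,5,6,7,8,8a-hexahydronaphthalen-2(1H)-one | CC=1C(=O)[C@@H](O)[C@@H]2C(C)(C)CCC[C@@]2(C)C=1C
F6 | step 11 | (1S,3R,4aR,8aR)-1,3-dihydroxy-3,4a,8,8-tetramethyl-4-methylidene-3,4,4a,5,6,7,8,8a-octahydronaphthalen-2(1H)-one | C[C@]1(O)C(=O)[C@@H](O)[C@@H]2C(C)(C)CCC[C@@]2(C)C1=C
F7 | step 15 | (1S,2R,3R,4R,4aR,8aR)-4-(hydroxymethyl)-3,4a,8,8-tetramethyldecahydronaphthalene-1,2,3-triol | C[C@]1(O)[C@H](O)[C@@H](O)[C@@H]2C(C)(C)CCC[C@@]2(C)[C@@H]1CO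
F8 | step 15 | (1S,2R,3R,4S,4aR,8aR)-4-(iodomethyl)-3,4a,8,8-tetramethyldecahydronaphthalene-1,2,3-triol | C[C@]1(O)[C@H](O)[C@@H](O)[C@@H]2C(C)(C)CCC[C@@]2(C)[C@@H]1CI
F9 | step 15 | (1S,2R,3R,4S,4aR,8aR)-3-hydroxy-4-(iodomethyl)-3,4a,8,8-tetramethyldecahydronaphthalene-1,2-diyl diacetate | C[C@]1(O)[C@H](OC(C)=O)[C@@H](OC(C)=O)[C@@H]2C(C)(C)CCC[C@@]2(C)[C@@H]1CI
F10 | step 15 | {[(1S,2R,3R,4S,4aR,8aR)-3,4-diacetoxy-2-hydroxy-2,5,5,8a-tetramethyldecahydronaphthalen-1-yl]methyl}zinc iodide | C[C@]1(O)[C@H](OC(C)=O)[C@@H](OC(C)=O)[C@@H]2C(C)(C)CCC[C@@]2(C)[C@@H]1C[Zn]I
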